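**Retrosynthetic overview**

- Numbering the chain C1–C7 from the guaiacyl end, the target is cut at C2–C3. C3–C7 with the oxygens on C3, C5 and C7 are an opened 6-aryl-4-methoxy-5,6-dihydro-2H-pyran-2-one (lactone C=O = C3, enol-ether carbon = C5, ring oxygen = O7); C1–C2 arrive as an E-styryl metal.
- Forward, one addition of the styrylcerium reagent to the lactone carbonyl forms C2–C3 and opens the ring. Mild acid then converts the C5 methyl enol ether into the enolised 3,5-dione, and buffered fluoride frees both phenols.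
- The lactone carries the C7 stereocentre, set by a Ti(OiPr)4/(S)-BINOL vinylogous Mukaiyama aldol of a dioxinone silyl dienolate with silylated 4-hydroxybenzaldehyde. The dihydropyranone is the only ring built (acylketene lactonisation, then O-methylation) and it is opened again in the key step.
- The E-styryl bromide comes from ferulic acid by silylation and bromodecarboxylation.

Key step: step 8

Assumption 1: the C3=C4 enol double bond of the target is a tautomeric feature of the 3,5-dione (keto form and both enol geometries interconvert), so only C1=C2 (E) and C7 (S) are stereo-elements to control.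

Assumption 2: (S)-BINOL is taken to give the (S)-carbinol, by analogy with other aryl aldehydes under Ti(OiPr)4/BINOL; should the sense prove opposite, (R)-BINOL is used and nothing else changes.

TBS = tert-butyldimethylsilyl.

**Route**

Step 1
Reactants: 1 4-hydroxybenzaldehyde
Product: 2 4-(tert-butyldimethylsilyloxy)benzaldehyde
Conditions: TBSCl, imidazole, DMF, rt
Reagents that add atoms: tert-butyldimethylsilyl chloride (TBSCl), CC(C)(C)[Si](C)(C)Cl
Why: Imidazole-mediated silylation of a phenol is standard silyl ether formation and leaves the aldehyde untouched.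

Step 2
Reactants: 3 2,2,6-trimethyl-4H-1,3-dioxin-4-one
Product: 5 2,2-dimethyl-6-methylene-4-(trimethylsilyloxy)-4H-1,3-dioxine, via lithium dienolate 4 (not isolated)
Conditions: LiN(iPr)2, THF, −78 °C; Me3SiCl, −78 °C to rt; distilled
Reagents that add atoms: chlorotrimethylsilane, C[Si](C)(C)Cl
Why: Kinetic deprotonation of the vinylogous methyl group and O-silylation of the dienolate is the established preparation of this acetoacetate-equivalent silyl dienolate (vinylogous silyl ketene acetal formation).

Step 3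
Reactants: 2 4-(tert-butyldimethylsilyloxy)benzaldehyde, 5 2,2-dimethyl-6-methylene-4-(trimethylsilyloxy)-4H-1,3-dioxine
Product: 7 (S)-6-{2-hydroxy-2-[4-(tert-butyldimethylsilyloxy)phenyl]ethyl}-2,2-dimethyl-4H-1,3-dioxin-4-one, via O-trimethylsilyl aldol adduct 6 (not isolated)
Conditions: Ti(OiPr)4 (10 mol %), (S)-BINOL (10 mol %), 4 Å MS, THF, −78 °C to rt; then 1 M HCl, THF, 0 °C
Reagents that add atoms: none
Why: This is a catalytic asymmetric vinylogous Mukaiyama aldol in which the γ-carbon of the dienolate attacks the titanium-bound aldehyde, the BINOL ligand directing attack to the Si face to set C7 as S; the brief cold acid treatment removes only the trimethylsilyl group.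

Step 4
Reactants: 7 (S)-6-{2-hydroxy-2-[4-(tert-butyldimethylsilyloxy)phenyl]ethyl}-2,2-dimethyl-4H-1,3-dioxin-4-one
Product: 9 (S)-6-[4-(tert-butyldimethylsilyloxy)phenyl]dihydro-2H-pyran-2,4(3H)-dione, via acylketene 8 (not isolated)
Conditions: toluene (0.02 M), 110 °C
Reagents that add atoms: none
Why: Thermal retro-hetero-Diels–Alder loss of acetone from the dioxinone gives an acylketene that the δ-hydroxyl traps to close the six-membered lactone under neutral conditions, which spare the base-labile aryl silyl ether and do not touch C7.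

Step 5
Reactants: 9 (S)-6-[4-(tert-butyldimethylsilyloxy)phenyl]dihydro-2H-pyran-2,4(3H)-dione
Product: 10 (S)-6-[4-(tert-butyldimethylsilyloxy)phenyl]-4-methoxy-5,6-dihydro-2H-pyran-2-one
Conditions: Me2SO4, K2CO3, acetone, rt
Reagents that add atoms: dimethyl sulfate, COS(=O)(=O)OC
Why: O-Alkylation of the potassium enolate of the vinylogous acid with the hard electrophile dimethyl sulfate is the standard way to the 4-methoxy-5,6-dihydro-2-pyranone, and anhydrous carbonate in acetone offers no nucleophile that would cleave the aryl silyl ether.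

Step 6
Reactants: 11 ferulic acid
Product: 13 (E)-3-[4-(tert-butyldimethylsilyloxy)-3-methoxyphenyl]acrylic acid, via bis-silylated silyl ester 12 (not isolated)
Conditions: TBSCl (2.3 equiv), imidazole, DMF, rt; then AcOH/THF/H2O, rt
Reagents that add atoms: tert-butyldimethylsilyl chloride (TBSCl), CC(C)(C)[Si](C)(C)Cl
Why: Exhaustive silylation followed by selective hydrolysis of the far more labile silyl ester leaves the aryl silyl ether in place (silyl ether formation and silyl ester solvolysis).

Step 7
Reactants: 13 (E)-3-[4-(tert-butyldimethylsilyloxy)-3-methoxyphenyl]acrylic acid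
Product: 14 (E)-[4-(2-bromovinyl)-2-methoxyphenoxy](tert-butyl)dimethylsilane
Conditions: NBS, Et3N (10 mol %), CH2Cl2, rt
Reagents that add atoms: N-bromosuccinimide, O=C1CCC(=O)N1Br
Why: The catalytic Hunsdiecker bromodecarboxylation of an electron-rich cinnamate proceeds by bromination of the alkene assisted by the para oxygen and loss of CO2 to give the E-β-bromostyrene, and masking the phenol suppresses ring bromination.

Step 8
Reactants: 14 (E)-[4-(2-bromovinyl)-2-methoxyphenoxy](tert-butyl)dimethylsilane, 10 (S)-6-[4-(tert-butyldimethylsilyloxy)phenyl]-4-methoxy-5,6-dihydro-2H-pyran-2-one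
Product: 18 (S,1E,4E)-7-hydroxy-5-methoxy-1-[4-(tert-butyldimethylsilyloxy)-3-methoxyphenyl]-7-[4-(tert-butyldimethylsilyloxy)phenyl]hepta-1,4-dien-3-one, via E-styryllithium 15 (not isolated), via E-styrylcerium dichloride 16 (not isolated), via lactol 17 (not isolated)
Conditions: 14 (1.2 equiv), t-BuLi (2.4 equiv), Et2O, −78 °C; CeCl3 (anhydrous, 1.3 equiv), THF, −78 °C; 10, THF, −78 °C; sat. aq NH4Cl, −78 °C to rt
Reagents that add atoms: none
Why: Bromine–lithium exchange with two equivalents of t-BuLi at −78 °C turns 14 into the E-alkenyllithium 15 with retention of geometry, and transmetalation to CeCl3 gives the hard, weakly basic alkenylcerium 16. This adds 1,2 to the lactone carbonyl C3 of 10, and the cerium-bound tetrahedral alkoxide should persist in the cold so that no ketone is exposed to further reagent. The cold quench frees lactol 17, which opens to the δ-hydroxy dienone 18 because the new carbonyl is a stabilised vinylogous ester. The closest known reaction type is the single addition of organolithium or organocerium reagents to δ-lactones giving δ-hydroxy ketones, applied here to a β-alkoxy enoate lactone. No ring is closed and no stereocentre is formed: C7 keeps the configuration of 10, C1=C2 keeps that of 14, and the C4=C5 geometry is the one imposed by the ring. The step needs carbonyl attack to beat addition–elimination at the methoxy-bearing C5, γ-deprotonation at C6 with ring-opening elimination, and a second addition; the oxophilic cerium reagent, the near-stoichiometric charge, the low temperature and the low acidity of this vinylogous carbonate secure that.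

Step 9
Reactants: 18 (S,1E,4E)-7-hydroxy-5-methoxy-1-[4-(tert-butyldimethylsilyloxy)-3-methoxyphenyl]-7-[4-(tert-butyldimethylsilyloxy)phenyl]hepta-1,4-dien-3-one
Product: 19 (S,1E)-3,7-dihydroxy-1-[4-(tert-butyldimethylsilyloxy)-3-methoxyphenyl]-7-[4-(tert-butyldimethylsilyloxy)phenyl]hepta-1,3-dien-5-one (enol form of the 3,5-dione)
Conditions: 1 M aq HCl, THF, 0 °C to rt, stopped at full conversion
Reagents that add atoms: water, O
Why: Acid-catalysed hydrolysis of a vinylogous ester (water adds to C5 of the protonated β-methoxy enone and methanol leaves) gives the 1,3-diketone, which rests as the enol conjugated with the styryl unit; aryl silyl ethers tolerate cold dilute acid and C7 is not involved.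

Step 10
Reactants: 19 (S,1E)-3,7-dihydroxy-1-[4-(tert-butyldimethylsilyloxy)-3-methoxyphenyl]-7-[4-(tert-butyldimethylsilyloxy)phenyl]hepta-1,3-dien-5-one
Product: 20 (S,1E)-3,7-dihydroxy-1-(4-hydroxy-3-methoxyphenyl)-7-(4-hydroxyphenyl)hepta-1,3-dien-5-one (enol form of the 3,5-dione; the target)
Conditions: Bu4NF, AcOH, THF, 0 °C
Reagents that add atoms: none
Why: Fluoride cleaves aryl silyl ethers rapidly, and buffering with acetic acid keeps the medium near neutral so that the β-hydroxy ketone should neither dehydrate nor undergo retro-aldol cleavage.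

**Compound list**

1 | 4-hydroxybenzaldehyde | O=Cc1ccc(O)cc1 | starting material
2 | 4-(tert-butyldimethylsilyloxy)benzaldehyde | O=Cc1ccc(O[Si](C)(C)C(C)(C)C)cc1 | intermediate
3 | 2,2,6-trimethyl-4H-1,3-dioxin-4-one | CC1=CC(=O)OC(C)(C)O1 | starting material
4 | lithium dienolate of 3 (not isolated) | C=C1C=C(O[Li])OC(C)(C)O1 | intermediate
5 | 2,2-dimethyl-6-methylene-4-(trimethylsilyloxy)-4H-1,3-dioxine | C=C1C=C(O[Si](C)(C)C)OC(C)(C)O1 | intermediate
6 | (S)-6-{2-[4-(tert-butyldimethylsilyloxy)phenyl]-2-(trimethylsilyloxy)ethyl}-2,2-dimethyl-4H-1,3-dioxin-4-one (not isolated) | CC1(C)OC(=O)C=C(C[C@H](O[Si](C)(C)C)c2ccc(O[Si](C)(C)C(C)(C)C)cc2)O1 | intermediate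
7 | (S)-6-{2-hydroxy-2-[4-(tert-butyldimethylsilyloxy)phenyl]ethyl}-2,2-dimethyl-4H-1,3-dioxin-4-one | CC1(C)OC(=O)C=C(C[C@H](O)c2ccc(O[Si](C)(C)C(C)(C)C)cc2)O1 | intermediate
8 | (S)-5-hydroxy-5-[4-(tert-butyldimethylsilyloxy)phenyl]-3-oxopent-1-en-1-one, the acylketene (not isolated) | O=C=CC(=O)C[C@H](O)c1ccc(O[Si](C)(C)C(C)(C)C)cc1 | intermediate
9 | (S)-6-[4-(tert-butyldimethylsilyloxy)phenyl]dihydro-2H-pyran-2,4(3H)-dione | O=C1CC(=O)O[C@H](c2ccc(O[Si](C)(C)C(C)(C)C)cc2)C1 | intermediate
10 | (S)-6-[4-(tert-butyldimethylsilyloxy)phenyl]-4-methoxy-5,6-dihydro-2H-pyran-2-one | COC1=CC(=O)O[C@H](c2ccc(O[Si](C)(C)C(C)(C)C)cc2)C1 | intermediate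
11 | ferulic acid | COc1cc(/C=C/C(=O)O)ccc1O | starting material
12 | tert-butyldimethylsilyl (E)-3-[4-(tert-butyldimethylsilyloxy)-3-methoxyphenyl]acrylate (not isolated) | COc1cc(/C=C/C(=O)O[Si](C)(C)C(C)(C)C)ccc1O[Si](C)(C)C(C)(C)C | intermediate
13 | (E)-3-[4-(tert-butyldimethylsilyloxy)-3-methoxyphenyl]acrylic acid | COc1cc(/C=C/C(=O)O)ccc1O[Si](C)(C)C(C)(C)C | intermediate
14 | (E)-[4-(2-bromovinyl)-2-methoxyphenoxy](tert-butyl)dimethylsilane | COc1cc(/C=C/Br)ccc1O[Si](C)(C)C(C)(C)C | intermediate
15 | (E)-2-[4-(tert-butyldimethylsilyloxy)-3-methoxyphenyl]vinyllithium (not isolated) | COc1cc(/C=C/[Li])ccc1O[Si](C)(C)C(C)(C)C | intermediate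
16 | (E)-2-[4-(tert-butyldimethylsilyloxy)-3-methoxyphenyl]vinylcerium dichloride (not isolated) | COc1cc(/C=C/[Ce](Cl)Cl)ccc1O[Si](C)(C)C(C)(C)C | intermediate
17 | (6S)-2-hydroxy-4-methoxy-2-{(E)-2-[4-(tert-butyldimethylsilyloxy)-3-methoxyphenyl]vinyl}-6-[4-(tert-butyldimethylsilyloxy)phenyl]-5,6-dihydro-2H-pyran, lactol as a mixture at C2 (not isolated) | COC1=CC(O)(/C=C/c2ccc(O[Si](C)(C)C(C)(C)C)c(OC)c2)O[C@H](c2ccc(O[Si](C)(C)C(C)(C)C)cc2)C1 | intermediate
18 | (S,1E,4E)-7-hydroxy-5-methoxy-1-[4-(tert-butyldimethylsilyloxy)-3-methoxyphenyl]-7-[4-(tert-butyldimethylsilyloxy)phenyl]hepta-1,4-dien-3-one | COc1cc(/C=C/C(=O)/C=C(\C[C@H](O)c2ccc(O[Si](C)(C)C(C)(C)C)cc2)OC)ccc1O[Si](C)(C)C(C)(C)C | intermediate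
19 | (S,1E)-3,7-dihydroxy-1-[4-(tert-butyldimethylsilyloxy)-3-methoxyphenyl]-7-[4-(tert-butyldimethylsilyloxy)phenyl]hepta-1,3-dien-5-one (enol form of the 3,5-dione) | COc1cc(/C=C/C(O)=C\C(=O)C[C@H](O)c2ccc(O[Si](C)(C)C(C)(C)C)cc2)ccc1O[Si](C)(C)C(C)(C)C | intermediate
20 | (S,1E)-3,7-dihydroxy-1-(4-hydroxy-3-methoxyphenyl)-7-(4-hydroxyphenyl)hepta-1,3-dien-5-one (enol form of the 3,5-dione) | COc1cc(/C=C/C(O)=C\C(=O)C[C@H](O)c2ccc(O)cc2)ccc1O | target

**Step count**

Total steps: 10. Longest linear sequence: 7 (steps 1, 3, 4, 5, 8, 9, 10 from 4-hydroxybenzaldehyde; the same length from the dioxinone through step 2).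

**Steps most likely to fail**

Step 8. The carbonyl of this vinylogous-carbonate lactone is a poor electrophile and this variant of lactone mono-addition is untested. The addition may be outrun by deprotonation at C6 followed by eliminative opening of the ring, or by attack at the methoxy-bearing C5. The tetrahedral adduct may also collapse before the quench and take up a second equivalent of reagent. The fallback sets out from 7 and comes back to the route at 20; it bypasses the lactone and the enol ether altogether.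
- The C7 hydroxyl of 7 is silylated (Et3SiCl, imidazole, CH2Cl2) to give (S)-6-{2-[4-(tert-butyldimethylsilyloxy)phenyl]-2-(triethylsilyloxy)ethyl}-2,2-dimethyl-4H-1,3-dioxin-4-one F1.
- Heating F1 with N,O-dimethylhydroxylamine in toluene (100 °C, sealed vessel) lets the amine capture the acylketene and gives (S)-5-[4-(tert-butyldimethylsilyloxy)phenyl]-N-methoxy-N-methyl-3-oxo-5-(triethylsilyloxy)pentanamide F2.
- F2 is converted into its enolate with LiN(SiMe3)2 (1 equiv, THF, −78 °C) and treated with styryllithium 15, made from 14 as in step 8. This Weinreb ketone synthesis on the chelated amide gives the O7-triethylsilyl, bis-TBS enolised diketone (S,1E)-3-hydroxy-1-[4-(tert-butyldimethylsilyloxy)-3-methoxyphenyl]-7-[4-(tert-butyldimethylsilyloxy)phenyl]-7-(triethylsilyloxy)hepta-1,3-dien-5-one F3.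
- HF·pyridine buffered with pyridine in THF removes all three silyl groups from F3 to give 20.

Step 9. Under acid the free C7 hydroxyl can add to the activated C3 carbonyl and the hemiketal can lose water, so that cyclodehydration to a dihydropyranone competes with hydrolysis of the enol ether. Ionisation of the electron-rich benzylic C7–O bond would erode the stereocentre or lead to elimination. The fallback sets out from 18 and comes back at 20; it removes the internal nucleophile before the acid step.
- O7 of 18 is capped (TBSCl, imidazole, DMF) to give (S,1E,4E)-5-methoxy-1-[4-(tert-butyldimethylsilyloxy)-3-methoxyphenyl]-7-(tert-butyldimethylsilyloxy)-7-[4-(tert-butyldimethylsilyloxy)phenyl]hepta-1,4-dien-3-one F4.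
- The enol ether of F4 is hydrolysed with aqueous HCl in THF to the tris-silylated enolised diketone (S,1E)-3-hydroxy-1-[4-(tert-butyldimethylsilyloxy)-3-methoxyphenyl]-7-(tert-butyldimethylsilyloxy)-7-[4-(tert-butyldimethylsilyloxy)phenyl]hepta-1,3-dien-5-one F5.
- HF·pyridine in THF then cleaves all three silyl ethers of F5 to give 20.

Step 3. Facial selectivity in the catalytic aldol may be insufficient with the electron-rich silyloxybenzaldehyde, or an uncatalysed or silyl-cation-promoted background reaction may dilute the enantiomeric purity of the only stereocentre. The fallback sets out from 7 of insufficient enantiomeric purity and comes back to the route at 7; it replaces C–C-bond-forming stereocontrol by ketone reduction.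
- Dess–Martin periodinane in CH2Cl2 oxidises the carbinol to the achiral aryl ketone 6-{2-[4-(tert-butyldimethylsilyloxy)phenyl]-2-oxoethyl}-2,2-dimethyl-4H-1,3-dioxin-4-one F6.
- Asymmetric transfer hydrogenation of F6 with RuCl(p-cymene)[(S,S)-TsDPEN] in HCO2H/Et3N returns (S)-7. By analogy with acetophenone-type aryl ketones the (S,S) catalyst is expected to give the S alcohol.

**Further compounds**

F1 | step 8 | (S)-6-{2-[4-(tert-butyldimethylsilyloxy)phenyl]-2-(triethylsilyloxy)ethyl}-2,2-dimethyl-4H-1,3-dioxin-4-one | CC1(C)OC(=O)C=C(C[C@H](O[Si](CC)(CC)CC)c2ccc(O[Si](C)(C)C(C)(C)C)cc2)O1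
F2 | step 8 | (S)-5-[4-(tert-butyldimethylsilyloxy)phenyl]-N-methoxy-N-methyl-3-oxo-5-(triethylsilyloxy)pentanamide | CON(C)C(=O)CC(=O)C[C@H](O[Si](CC)(CC)CC)c1ccc(O[Si](C)(C)C(C)(C)C)cc1
F3 | step 8 | (S,1E)-3-hydroxy-1-[4-(tert-butyldimethylsilyloxy)-3-methoxyphenyl]-7-[4-(tert-butyldimethylsilyloxy)phenyl]-7-(triethylsilyloxy)hepta-1,3-dien-5-one | COc1cc(/C=C/C(O)=C\C(=O)C[C@H](O[Si](CC)(CC)CC)c2ccc(O[Si](C)(C)C(C)(C)C)cc2)ccc1O[Si](C)(C)C(C)(C)C
F4 | step 9 | (S,1E,4E)-5-methoxy-1-[4-(tert-butyldimethylsilyloxy)-3-methoxyphenyl]-7-(tert-butyldimethylsilyloxy)-7-[4-(tert-butyldimethylsilyloxy)phenyl]hepta-1,4-dien-3-one | COc1cc(/C=C/C(=O)/C=C(\C[C@H](O[Si](C)(C)C(C)(C)C)c2ccc(O[Si](C)(C)C(C)(C)C)cc2)OC)ccc1O[Si](C)(C)C(C)(C)C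
F5 | step 9 | (S,1E)-3-hydroxy-1-[4-(tert-butyldimethylsilyloxy)-3-methoxyphenyl]-7-(tert-butyldimethylsilyloxy)-7-[4-(tert-butyldimethylsilyloxy)phenyl]hepta-1,3-dien-5-one | COc1cc(/C=C/C(O)=C\C(=O)C[C@H](O[Si](C)(C)C(C)(C)C)c2ccc(O[Si](C)(C)C(C)(C)C)cc2)ccc1O[Si](C)(C)C(C)(C)C
F6 | step 3 | 6-{2-[4-(tert-butyldimethylsilyloxy)phenyl]-2-oxoethyl}-2,2-dimethyl-4H-1,3-dioxin-4-one | CC1(C)OC(=O)C=C(CC(=O)c2ccc(O[Si](C)(C)C(C)(C)C)cc2)O1
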